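**Plan**

- Retrosynthesis: remove the C2 tiglate and the C13 acetate, return C13 to a carboxyl group and open the lactone (O8–C12) to a C8 ketone plus a C11 gem-diester. Then cut C6–C7 and O–C5 together, then C7–C11 (aldol to diethyl ketomalonate), C7–C8 (ester to bromomethyl ketone), C10–C14 (conjugate addition), C9=C10 (cross-metathesis), and the C1, C4 and C5 appendages of a 4-silyloxycyclopentenone.
- Forward: the cyclopentane is bought as the enone and the chain C10–C9–C8–C7–C11 is grown on C1. One flask then closes the cycloheptanone (C6–C7) and the tetrahydrofuran (O–C5); reduction at C8 closes the γ-lactone; the two esters come last.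
- Enabling feature: the tetrahydrofuran O–C11–C7–C6–C5 shares its C5–C6–C7 edge with the seven-membered ring, and C6 is a bare CH2 between the oxygenated quaternary C5 and C7. A C8 ketone therefore makes C7 an α-keto radical site (and keeps it epimerisable), the 5-exomethylene C5=C6 is its acceptor, and the 4α-hydroxyl next to C5 relays the C5 electrophile as an epoxide that the C11 hydroxyl opens.
- Stereochemistry: C2 comes from the enone; C1 and C4 from anti additions on the cyclopentanone; C10 from a chiral copper catalyst; C5 from anti opening of the 4α,5α-epoxide; C7 from equilibration next to the C8 ketone; C8 from exo hydride attack on the cage; C11 from the fact that only one of the two ester groups can reach O8.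

Key step: step 8

Remark: guaiane numbering of the target is used for all intermediates (C1–C5 five-membered ring, C5–C10 and C1 seven-membered ring, C11–C13 on C7, C14 on C10, C15 on C4; α is the face of H-1); 1 is taken as purchasable in enantiopure form, and bromohydrin 17 is carried as a mixture of C7 epimers because C7 becomes a radical and is later equilibrated.

**Step 1**
Reactants: 1 (S)-4-(tert-butyldimethylsilyloxy)cyclopent-2-en-1-one; 2 vinylmagnesium bromide; 3 N,N-dimethylmethyleneiminium iodide (Eschenmoser's salt)
Product: 4 all-trans 2-[(dimethylamino)methyl]-3-vinyl-4-(tert-butyldimethylsilyloxy)cyclopentan-1-one (C1 β-vinyl, C2 α-OTBS, C5 α-CH2NMe2, C4 ketone)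
Conditions: CuBr·SMe2 (10 mol %), THF, −78 °C; then 3, −78 → 0 °C
Reagents that add atoms: vinylmagnesium bromide (C=C[Mg]Br); N,N-dimethylmethyleneiminium iodide (C=[N+](C)C.[I-])
Why: Copper-catalysed conjugate addition should put the vinyl group on C1 anti to the C2 silyloxy group, and the enolate should be aminomethylated at C5 anti to the new vinyl group (three-component enone coupling with Mannich trapping), so C1 is set and C5 carries a masked methylene.

**Step 2**
Reactants: 4; 5 methylmagnesium bromide
Product: 6 1-methyl-2-[(dimethylamino)methyl]-3-vinyl-4-(tert-butyldimethylsilyloxy)cyclopentan-1-ol (4α-OH, 4β-CH3)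
Conditions: CeCl3 (anhydrous), THF, −78 °C; aq NH4Cl
Reagents that add atoms: methylmagnesium bromide (C[Mg]Br)
Why: Organocerium-mediated 1,2-addition (Imamoto conditions) should avoid enolisation and loss of the β-silyloxy group and deliver methyl to the β face, anti to the adjacent C5 aminomethyl group and to the C2 silyloxy group, which sets C4.

**Step 3**
Reactants: 6
Product: 8 1-methyl-2-methylene-3-vinyl-4-(tert-butyldimethylsilyloxy)cyclopentan-1-ol (4α-OH, 1β-vinyl, 2α-OTBS), via amine N-oxide 7 (not isolated)
Conditions: mCPBA, CH2Cl2, −20 °C; filtration through basic Al2O3; THF/DMSO, 60 °C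
Reagents that add atoms: none
Why: N-Oxidation of the tertiary amine should be faster than epoxidation of the monosubstituted alkene, and the amine oxide should undergo syn Cope elimination through its only β-hydrogen (H-5) to give the 5-exomethylene.

**Step 4**
Reactants: 8; 9 methyl acrylate
Product: 10 methyl (E)-3-[(1β)-cyclopentyl]acrylate, i.e. 8 with CH=CH–CO2Me in place of vinyl
Conditions: second-generation Hoveyda–Grubbs catalyst RuCl2(H2IMes)(=CH-C6H4-2-OiPr) (5 mol %), CH2Cl2, 40 °C
Reagents that add atoms: methyl acrylate (C=CC(=O)OC)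
Why: Olefin cross-metathesis of the monosubstituted vinyl group with an acrylate should be E-selective, while the 1,1-disubstituted exomethylene next to the quaternary C4 should not engage the catalyst.

**Step 5**
Reactants: 10; 5 methylmagnesium bromide
Product: 11 methyl (3R)-3-[cyclopentyl]butanoate (10R; C8 methyl ester)
Conditions: CuI (2 mol %), (S)-Tol-BINAP (3 mol %), t-BuOMe, −20 °C; aq NH4Cl
Reagents that add atoms: methylmagnesium bromide (C[Mg]Br)
Why: Copper-catalysed asymmetric conjugate addition of a Grignard reagent to an E-enoate should create C10 under catalyst control; the ligand antipode named is the one expected to place methyl on the face that gives 10R, and the sense is to be confirmed on the first run, both antipodes being available.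

**Step 6**
Reactants: 11; 12 dibromomethane
Product: 13 1-bromo-(4R)-4-[cyclopentyl]pentan-2-one (bromomethyl ketone, C7H2Br–C8=O)
Conditions: MeLi, THF, −78 °C (MeLi added to 11 and 12); aq NH4Cl at −78 °C
Reagents that add atoms: dibromomethane (BrCBr)
Why: Bromomethyllithium formed by Br/Li exchange in the presence of the ester should add once, giving a tetrahedral intermediate that is stable at −78 °C and collapses to the bromomethyl ketone on quench (halomethyllithium homologation of esters).

**Step 7**
Reactants: 13; 14 diethyl ketomalonate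
Product: 17 diethyl 2-hydroxy-2-[1-bromo-2-oxo-(4R)-4-(cyclopentyl)pentyl]malonate (C7 epimers), via bromo enol silane 15 (not isolated), via bis-silyl aldol adduct 16 (not isolated)
Conditions: TMSOTf, Et3N, CH2Cl2, 0 °C; then 14, TMSOTf (cat.), −78 °C; then citric acid, MeOH/H2O, 0 °C
Reagents that add atoms: diethyl ketomalonate (CCOC(=O)C(=O)C(=O)OCC)
Why: Enolisation towards the more acidic bromine-bearing C7 should give the bromo enol silane, which adds to the very electrophilic central carbonyl of the tricarbonyl compound (Mukaiyama aldol) without free alkoxide, so that neither retro-aldol nor Darzens closure intervenes; mild acid then frees both hydroxyl groups, and C11 is not stereogenic.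

**Step 8**
Reactants: 17
Product: 20 diethyl 2α-(tert-butyldimethylsilyloxy)-4α-hydroxy-8-oxo-5β,11-epoxy-1αH,7αH,10βH-guaiane-12,13-dioate (cage keto diester), via tertiary bromide 18 (not isolated), via 4α,5α-epoxide 19 (not isolated)
Conditions: fac-Ir(ppy)3 (1 mol %), 2,6-lutidine (1.1 equiv), MeCN (0.01 M), blue LEDs, rt; then CSA (0.3 equiv), 40 °C, same flask
Reagents that add atoms: none
Why: Excited fac-Ir(ppy)3 reduces the C7–Br bond to an electrophilic α-keto radical that adds to the CH2 terminus (C6) of the electron-rich 5-exomethylene; the tertiary C5 radical takes up bromine from 17 (or is oxidised by the tetravalent iridium species), and the C5 electrophile is captured by the neighbouring 4α-hydroxyl as the 4α,5α-epoxide. The added acid then lets C7 equilibrate through the enol of the C8 ketone and opens the epoxide with the C11 hydroxyl, so that C6–C7 and O–C5 arise in one flask. The closest known reaction types are the photoredox atom-transfer radical cyclisation of α-bromo carbonyl compounds onto 1,1-disubstituted alkenes and the acid-catalysed opening of a fully substituted epoxide by a tethered hydroxyl with inversion, as in polyether synthesis. The cycloheptanone closes 7-endo-trig and the tetrahydrofuran 5-exo-tet. C5 is controlled by the C4 stereocentre, because the epoxide must lie on the α face and is opened anti, which gives the 5β-ether and returns the 4α-hydroxyl; C7 is controlled by equilibration, because only the epimer with C11 on the β face can reach C5 from behind the epoxide, and it is drained irreversibly. The step needs 7-endo over 6-exo addition, secured by the 1,1-disubstituted alkene and the polarity match of the radical with its CH2 terminus, and 5-exo over 6-endo epoxide opening, secured by the shorter tether to C5.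

**Step 9**
Reactants: 20
Product: 22 ethyl 2α-(tert-butyldimethylsilyloxy)-4α-hydroxy-5β,11-epoxy-1αH,7αH,8αH,10βH-guaian-8β,12-olid-13-oate (lactone ester), via hydroxy diester 21 (not isolated)
Conditions: NaBH4, EtOH, −20 → 0 °C; aq NH4Cl, rt
Reagents that add atoms: none
Why: Borohydride should attack the C8 ketone from the side of the one-carbon C6 bridge, away from the ester-bearing O–C11 bridge, so that the 8β-alkoxide arises next to the syn ethoxycarbonyl group and closes the cis-fused γ-lactone; only that ester can reach, which sets C11 as well as C8.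

**Step 10**
Reactants: 22
Product: 24 2α-(tert-butyldimethylsilyloxy)-4α-hydroxy-5β,11-epoxyguaian-8β,12-olid-13-oic acid (lactone acid), via dilithium dicarboxylate 23 (not isolated)
Conditions: LiOH, THF/H2O, 0 °C; then 1 M HCl to pH 2, 0 °C
Reagents that add atoms: lithium hydroxide ([Li+].[OH-])
Why: Saponification of the remaining ethyl ester, with reversible opening of the lactone, followed by acidification should re-form the only possible γ-lactone and leave the other carboxyl group free.

**Step 11**
Reactants: 24
Product: 25 2α-(tert-butyldimethylsilyloxy)-4α,13-dihydroxy-5β,11-epoxyguaian-8β,12-olide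
Conditions: BH3·SMe2, THF, 0 °C → rt; MeOH
Reagents that add atoms: none
Why: Borane should reduce the free carboxylic acid much faster than the lactone and leave the silyl ether untouched (chemoselective acid reduction).

**Step 12**
Reactants: 25; 26 acetic anhydride
Product: 27 13-acetoxy-2α-(tert-butyldimethylsilyloxy)-4α-hydroxy-5β,11-epoxyguaian-8β,12-olide
Conditions: pyridine, DMAP (cat.), CH2Cl2, 0 °C
Reagents that add atoms: acetic anhydride (CC(=O)OC(C)=O)
Why: The primary C13 alcohol should be acetylated selectively, since the tertiary C4 alcohol does not react under these conditions.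

**Step 13**
Reactants: 27
Product: 28 13-acetoxy-2α,4α-dihydroxy-5β,11-epoxyguaian-8β,12-olide
Conditions: HF·pyridine, pyridine/THF, 0 °C → rt
Reagents that add atoms: none
Why: Buffered fluoride cleavage of the secondary silyl ether should leave the acetate and the lactone intact.

**Step 14**
Reactants: 28; 29 tigloyl chloride
Product: 30 13-acetoxy-4α-hydroxy-2α-tigloyloxy-5β,11-epoxy-1αH,7αH,8αH,10βH-guaian-8β,12-olide (CNP0112086.1)
Conditions: pyridine, DMAP (cat.), CH2Cl2, 0 °C → rt
Reagents that add atoms: tigloyl chloride (C/C=C(\C)C(Cl)=O)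
Why: Acylation of the secondary C2 alcohol under nucleophilic catalysis should leave the tertiary C4 alcohol untouched, and pyridine as the only base avoids deconjugation of the E-configured tigloyl group.

**Compound list**

1 | (S)-4-(tert-butyldimethylsilyloxy)cyclopent-2-en-1-one | O=C1C[C@H](O[Si](C)(C)C(C)(C)C)C=C1 | starting material
2 | vinylmagnesium bromide | C=C[Mg]Br | starting material
3 | N,N-dimethylmethyleneiminium iodide | C=[N+](C)C.[I-] | starting material
4 | all-trans 2-[(dimethylamino)methyl]-3-vinyl-4-(tert-butyldimethylsilyloxy)cyclopentan-1-one | CC(C)(C)[Si](C)(C)O[C@H]1CC(=O)[C@@H](CN(C)C)[C@@H]1C=C | intermediate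
5 | methylmagnesium bromide | C[Mg]Br | starting material
6 | 1-methyl-2-[(dimethylamino)methyl]-3-vinyl-4-(tert-butyldimethylsilyloxy)cyclopentan-1-ol (4α-OH) | CC(C)(C)[Si](C)(C)O[C@H]1C[C@@](C)(O)[C@@H](CN(C)C)[C@@H]1C=C | intermediate
7 | N-oxide of 6 | CC(C)(C)[Si](C)(C)O[C@H]1C[C@@](C)(O)[C@@H](C[N+](C)(C)[O-])[C@@H]1C=C | intermediate
8 | 1-methyl-2-methylene-3-vinyl-4-(tert-butyldimethylsilyloxy)cyclopentan-1-ol | CC(C)(C)[Si](C)(C)O[C@H]1C[C@@](C)(O)C(=C)[C@@H]1C=C | intermediate
9 | methyl acrylate | C=CC(=O)OC | starting material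
10 | methyl (E)-3-(cyclopentyl)acrylate derived from 8 | CC(C)(C)[Si](C)(C)O[C@H]1C[C@@](C)(O)C(=C)[C@@H]1/C=C/C(=O)OC | intermediate
11 | methyl (3R)-3-(cyclopentyl)butanoate (10R) | CC(C)(C)[Si](C)(C)O[C@H]1C[C@@](C)(O)C(=C)[C@@H]1[C@H](C)CC(=O)OC | intermediate
12 | dibromomethane | BrCBr | starting material
13 | bromomethyl ketone (1-bromo-4-(cyclopentyl)pentan-2-one, 10R) | CC(C)(C)[Si](C)(C)O[C@H]1C[C@@](C)(O)C(=C)[C@@H]1[C@H](C)CC(=O)CBr | intermediate
14 | diethyl ketomalonate | CCOC(=O)C(=O)C(=O)OCC | starting material
15 | (Z)-bromo enol silane of 13 with C4–OTMS | CC(C)(C)[Si](C)(C)O[C@H]1C[C@@](C)(O[Si](C)(C)C)C(=C)[C@@H]1[C@H](C)C/C(O[Si](C)(C)C)=C/Br | intermediate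
16 | bis-silylated aldol adduct (C4–OTMS, C11–OTMS) | CC(C)(C)[Si](C)(C)O[C@H]1C[C@@](C)(O[Si](C)(C)C)C(=C)[C@@H]1[C@H](C)CC(=O)C(Br)C(O[Si](C)(C)C)(C(=O)OCC)C(=O)OCC | intermediate
17 | bromohydrin keto diester (C7 epimers) | CC(C)(C)[Si](C)(C)O[C@H]1C[C@@](C)(O)C(=C)[C@@H]1[C@H](C)CC(=O)C(Br)C(O)(C(=O)OCC)C(=O)OCC | intermediate
18 | tertiary C5 bromide of the cyclised cycloheptanone (C5 and C7 epimers) | CC(C)(C)[Si](C)(C)O[C@H]1C[C@@](C)(O)C2(Br)CC(C(=O)C[C@@H](C)[C@H]12)C(O)(C(=O)OCC)C(=O)OCC | intermediate
19 | 4α,5α-epoxide of the cyclised cycloheptanone (C7 epimers) | CC(C)(C)[Si](C)(C)O[C@H]1C[C@@]2(C)O[C@]23CC(C(=O)C[C@@H](C)[C@H]13)C(O)(C(=O)OCC)C(=O)OCC | intermediate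
20 | cage keto diester | CC(C)(C)[Si](C)(C)O[C@H]1C[C@@](C)(O)[C@@]23C[C@@H](C(=O)C[C@@H](C)[C@H]12)C(C(=O)OCC)(C(=O)OCC)O3 | intermediate
21 | 8β-hydroxy diester | CC(C)(C)[Si](C)(C)O[C@H]1C[C@@](C)(O)[C@@]23C[C@@H]([C@H](O)C[C@@H](C)[C@H]12)C(C(=O)OCC)(C(=O)OCC)O3 | intermediate
22 | lactone ethyl ester | CC(C)(C)[Si](C)(C)O[C@H]1C[C@@](C)(O)[C@@]23C[C@H]4[C@@H](C[C@@H](C)[C@H]12)OC(=O)[C@@]4(C(=O)OCC)O3 | intermediate
23 | dilithium 8β-hydroxy dicarboxylate | [Li+].[Li+].CC(C)(C)[Si](C)(C)O[C@H]1C[C@@](C)(O)[C@@]23C[C@@H]([C@H](O)C[C@@H](C)[C@H]12)C(C(=O)[O-])(C(=O)[O-])O3 | intermediate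
24 | lactone acid | CC(C)(C)[Si](C)(C)O[C@H]1C[C@@](C)(O)[C@@]23C[C@H]4[C@@H](C[C@@H](C)[C@H]12)OC(=O)[C@@]4(C(=O)O)O3 | intermediate
25 | 13-hydroxy lactone | CC(C)(C)[Si](C)(C)O[C@H]1C[C@@](C)(O)[C@@]23C[C@H]4[C@@H](C[C@@H](C)[C@H]12)OC(=O)[C@@]4(CO)O3 | intermediate
26 | acetic anhydride | CC(=O)OC(C)=O | starting material
27 | 13-acetoxy lactone, C2 silyl ether | CC(C)(C)[Si](C)(C)O[C@H]1C[C@@](C)(O)[C@@]23C[C@H]4[C@@H](C[C@@H](C)[C@H]12)OC(=O)[C@@]4(COC(C)=O)O3 | intermediate
28 | 13-acetoxy-2α,4α-diol | O[C@H]1C[C@@](C)(O)[C@@]23C[C@H]4[C@@H](C[C@@H](C)[C@H]12)OC(=O)[C@@]4(COC(C)=O)O3 | intermediate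
29 | tigloyl chloride | C/C=C(\C)C(Cl)=O | starting material
30 | CNP0112086.1 | C/C=C(\C)C(=O)O[C@H]1C[C@@](C)(O)[C@@]23C[C@H]4[C@@H](C[C@@H](C)[C@H]12)OC(=O)[C@@]4(COC(C)=O)O3 | target

Total step count: 14. Longest linear sequence: 14 steps (from 1).

**Steps most likely to fail**

Step 8. The α-keto radical may be reduced before the slow 7-endo closure, and in the acid stage the fully substituted epoxide may rearrange or eliminate before C7 has equilibrated. The fallback changes the radical manifold to degenerative xanthate transfer, which uses no reductant and gives the radical a long effective lifetime. From 17, displacement of bromide with potassium O-ethyl xanthate in acetone would give the S-(2-oxoalkyl) xanthate F1. Heating F1 with portions of dilauroyl peroxide in 1,2-dichloroethane would give, by xanthate-transfer 7-endo cyclisation, the tertiary C5 xanthate F2. AgOTf with 2,6-lutidine would ionise the C5–S bond with participation of the 4α-hydroxyl and so return to epoxide 19, from which the acid stage of step 8 leads to 20.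

Step 5. The γ-stereocentre at C1 may oppose the catalyst, giving poor or reversed facial selectivity at C10. The fallback replaces catalyst control by an auxiliary whose sense follows from the chelated syn-s-cis model. (R)-4-Phenyloxazolidin-2-one would be acylated with acryloyl chloride (n-BuLi, THF) to (R)-3-acryloyl-4-phenyloxazolidin-2-one F3. From 8, cross-metathesis with F3 under the conditions of step 4 would give the N-enoyl imide F4. MeMgBr with CuBr·SMe2 would add methyl anti to the phenyl group to give the 10R imide F5, and MeMgBr in MeOH (magnesium methoxide) would release methyl ester 11.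

Step 7. Enolisation may occur towards C9 instead of C7, and the adduct may revert by retro-aldol during desilylation. The fallback is a Darzens condensation, in which only the aldolate formed through the C7 enolate can close, so that the wrong enolate is corrected by reversal. From 13, reaction with 14 and Cs2CO3 in MeCN at 0 °C would give the glycidic keto diester F6. MgBr2·OEt2 in Et2O would reopen F6 at C7, the carbon α to the ketone, and return bromohydrin 17.

**Further compounds**

F1 | step 8 | S-(2-oxoalkyl) O-ethyl xanthate from 17 | CC(C)(C)[Si](C)(C)O[C@H]1C[C@@](C)(O)C(=C)[C@@H]1[C@H](C)CC(=O)C(SC(=S)OCC)C(O)(C(=O)OCC)C(=O)OCC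
F2 | step 8 | tertiary C5 xanthate of the cyclised cycloheptanone | CC(C)(C)[Si](C)(C)O[C@H]1C[C@@](C)(O)C2(SC(=S)OCC)CC(C(=O)C[C@@H](C)[C@H]12)C(O)(C(=O)OCC)C(=O)OCC
F3 | step 5 | (R)-3-acryloyl-4-phenyloxazolidin-2-one | C=CC(=O)N1[C@H](c2ccccc2)COC1=O
F4 | step 5 | N-enoyl imide from 8 | CC(C)(C)[Si](C)(C)O[C@H]1C[C@@](C)(O)C(=C)[C@@H]1/C=C/C(=O)N1[C@H](c2ccccc2)COC1=O
F5 | step 5 | 10R imide adduct | CC(C)(C)[Si](C)(C)O[C@H]1C[C@@](C)(O)C(=C)[C@@H]1[C@H](C)CC(=O)N1[C@H](c2ccccc2)COC1=O
F6 | step 7 | glycidic keto diester (C7–C11 epoxide) | CC(C)(C)[Si](C)(C)O[C@H]1C[C@@](C)(O)C(=C)[C@@H]1[C@H](C)CC(=O)C1OC1(C(=O)OCC)C(=O)OCC
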